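At early times the grey and green runs read alike: after 3.00 h each holds 55% of its Qb, which is becoming Qd in a flask dosed with a trace of Qe.

the same everywhere: Qb 0.092 M; Qe 0.015 mol%
- grey: temperature 37 °C; the very flask that is asked about, followed so far
- green: temperature 32 °C; run made earlier
- flask: temperature 37 °C; time 40 h

| run | time / h | Qd / % | Qb / % |
|---|---|---|---|
| grey | 3.00 | 48 | 55 |
| grey | 8.00 | 67 | 32 |
| grey | 15.0 | 76 | 24 |
| grey | 40.0 | 85 | 14 |
| green | 3.00 | 46 | 55 |
| green | 8.00 | 70 | 31 |
| green | 15.0 | 81 | 20 |
| green | 40.0 | 86 | 13 |

(scatter of a reading: 1.5 percentage points)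

- larch: at 40 h add Qe, 100% of the amount charged, then wait 3.0 d
- birch: change nothing and wait 3.0 d more
- cedar: at 40 h take out 90% of the Qd then present, then wait 3.0 d

* Qd, in percent of the Qb first charged, at 40 h
* which option adds most Qd ("none" when 2 percentage points or less is all one gets) (larch / birch / cedar / none)
* Qd present, with what was taken out counted in, in percent of the Qb first charged, after birch
* Qd present, with what was taken out counted in, in percent of the Qb first charged, after cedar

- what is taken out of Qd is counted as made
- the numbers in the tables scatter with a standard deviation of 1.5 percentage points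
- additions bring no volume worth counting

Later the grey curve bends. Replacing it by its mean slope over two windows gives the time constant of the falling rate, and from that the reserve number N, the Qd still to come at that falling rate divided by the Qb left at 40.0 h:

mean rate, 8.00 h to 15.0 h: ra = 0.0129 h⁻¹
mean rate, 15.0 h to 40.0 h: rb = 0.00360 h⁻¹
time constant: tau = 12.6 h
grey: N = 0.120

With N below one, the rate as reckoned dies away with Qb still in the grey flask. The wait of 3.0 d is far longer than tau, so this reckoning gives birch the whole tail, 1.7 percentage points.

The green run tests this. It gives N = 0.0239, also small, so N tells of both runs that the rate falls away, not why. A dying catalyst and a ceiling read alike in these readings. This reckoning bets on a dying catalyst, with Qe as its charge: rolled back to the start of the curve, the estimate of N for a fresh charge of Qe becomes 2.88, above one, so this reckoning puts larch first.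

The forecast differs. It gives 85.5% now, 87% after birch and 92% after cedar, and picks cedar, since “removing product reopens the driving force”.

The grey flask gives 83.4% at 40.0 h. Larch adds 6.9 points, more than birch or cedar, which each add 2 points and end alike at 85.3%.

    Qe ⇌ Qa (K = 0.440, k = 2.10 × 10⁻⁴ s⁻¹, Ea = 90.0 kJ mol⁻¹, ΔH = −52.0 kJ mol⁻¹)
    Qb + Qa → Qd + Qa, rate k2*[Qb]^2.5*[Qa]/(1 + ([Qb]/Kh2)^2.5) (0.170 M, k = 1200 L²·⁵ mol⁻²·⁵ s⁻¹, Ea = 37.0 kJ mol⁻¹)
    Qb → Qf (k = 9.40 × 10⁻⁸ s⁻¹, Ea = 120 kJ mol⁻¹)
    Qa → Qc (k = 3.90 × 10⁻⁵ s⁻¹, Ea = 276 kJ mol⁻¹)
    (constants at 37 °C)

By that step alone Qa passes into Qc with a half-life of 4.9 h, far shorter than the 85 d of Qb passing into Qf at 40.0 h, and at 40.0 h the grey flask has 80.5% of its catalyst as Qc with 16% of its Qb left, on which N gives 1.9 points against the 2 points that birch adds. The repeat at 52 °C has an empty reserve at 40.0 h, with Qa 0%, Qe 0% and Qb still 78.5%.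

All runs were computed on assumed constants, and the scatter is random.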